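**Retrosynthetic overview** (drimane numbering: ring A = C1–C5, C10; ring B = C5–C10; C11 = CH2O on C9; C12 = exocyclic CH2 on C8)
1. Target ⇒ Mitsunobu ether at C11 with bought umbelliferone, C3 isovalerate, and C8=CH2 from a C8 ketone ⇒ a trans-fused 3-oxo-Δ6-octalin carrying C11–OSi.
2. Ring A ⇒ C4–C5 (carbanion-accelerated Claisen rearrangement) and C1–C2 (Knoevenagel condensation) are cut in one operation, giving a ring B cyclohex-2-enol with a formyl group on the quaternary C10 and 3-methyl-1-(phenylsulfonyl)buta-1,2-diene as the C2–C3–C4 unit.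
3. Enabling feature: in ring A the C3 oxygen lies between the C2 methylene and the gem-dimethyl carbon C4 (a hidden 2-oxyallyl, i.e. 1,1-dimethylallene, unit); C5 is the allylic terminus of C5=C6–C7–O in ring B; C1 is a non-enolisable aldehyde carbon on C10, 1,5 to the C3 carbonyl.
4. Ring B ⇒ catalytic enantioselective Diels–Alder reaction of an (E)-2-methyl-4-silyloxybut-2-enal with a 2-silyloxybutadiene (sets C9 and C10), then Saegusa–Ito oxidation and Luche reduction (sets the C7 carbinol, which relays its chirality to C5 and is then lost).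
5. Order of ring formation: ring B (Diels–Alder), then ring A (key step); the coumarin is attached last. The C6=C7 alkene left by the sigmatropic shift is the handle for oxidising C8.

Key step: step 9

Assumption: the oxazaborolidinium catalyst in step 6 is taken to direct the diene to the Re face of the α-carbon of the enal, following the formyl C–H···O binding model for 2-substituted enals; if the opposite sense is found, the enantiomeric catalyst is used in the same step.
Assumption: benzenesulfenyl chloride is not bought but made in the flask from diphenyl disulfide and SO2Cl2.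

**Route**

Step 1
Reactants: 1 2-methylbut-3-yn-2-ol
Product: 3 [(3-methylbuta-1,2-dien-1-yl)sulfinyl]benzene (racemic at sulfur), via sulfenate ester 2 (not isolated)
Conditions: PhSSPh, SO2Cl2, CH2Cl2, 0 °C; then 1, Et3N, −78 °C to rt
Reagents that add atoms: diphenyl disulfide, c1ccc(SSc2ccccc2)cc1
Why: O-sulfenylation of the tertiary propargylic alcohol should give the sulfenate, which rearranges spontaneously by a [2,3]-sigmatropic shift (propargyl sulfenate to allenyl sulfoxide rearrangement).

Step 2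
Reactants: 3 [(3-methylbuta-1,2-dien-1-yl)sulfinyl]benzene
Product: 4 [(3-methylbuta-1,2-dien-1-yl)sulfonyl]benzene
Conditions: mCPBA, CH2Cl2, 0 °C
Reagents that add atoms: 3-chloroperoxybenzoic acid, O=C(OO)c1cccc(Cl)c1
Why: peracid oxidation of the sulfoxide at sulfur should be much faster than epoxidation of the electron-poor allene.

Step 3
Reactants: 5 but-3-en-2-one
Product: 6 2-[(triisopropylsilyl)oxy]buta-1,3-diene
Conditions: TIPSOTf, Et3N, Et2O, 0 °C to rt
Reagents that add atoms: triisopropylsilyl trifluoromethanesulfonate, CC(C)[Si](C(C)C)(C(C)C)OS(=O)(=O)C(F)(F)F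
Why: soft enolisation and O-silylation at the only enolisable position of the enone (silyl enol ether formation) should give the 2-silyloxy diene.

Step 4
Reactants: 7 3-methylbut-2-en-1-ol
Product: 8 tert-butyl[(3-methylbut-2-en-1-yl)oxy]diphenylsilane
Conditions: TBDPSCl, imidazole, DMF, rt
Reagents that add atoms: tert-butyl(chloro)diphenylsilane, CC(C)(C)[Si](Cl)(c1ccccc1)c1ccccc1
Why: standard silylation of a primary alcohol; the acid- and base-stable TBDPS ether is chosen to last until step 16.

Step 5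
Reactants: 8 tert-butyl[(3-methylbut-2-en-1-yl)oxy]diphenylsilane
Product: 10 (E)-4-[(tert-butyldiphenylsilyl)oxy]-2-methylbut-2-enal, via allylic alcohol 9 (not isolated)
Conditions: SeO2, 1,4-dioxane, 80 °C
Reagents that add atoms: selenium dioxide, O=[Se]=O
Why: SeO2 allylic oxidation (ene reaction, then [2,3]-sigmatropic shift) attacks the (E)-methyl group at the more substituted alkene terminus and carries the allylic alcohol on to the enal, so the E geometry follows from the mechanism.

Step 6
Reactants: 10 (E)-4-[(tert-butyldiphenylsilyl)oxy]-2-methylbut-2-enal; 6 2-[(triisopropylsilyl)oxy]buta-1,3-diene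
Product: 11 (1R,6R)-6-{[(tert-butyldiphenylsilyl)oxy]methyl}-1-methyl-4-[(triisopropylsilyl)oxy]cyclohex-3-ene-1-carbaldehyde
Conditions: (S)-3,3-diphenyl-1-(o-tolyl)tetrahydro-1H,3H-pyrrolo[1,2-c][1,3,2]oxazaborole (20 mol %), Tf2NH (17 mol %), CH2Cl2, −78 to −40 °C
Reagents that add atoms: none
Why: catalytic enantioselective Diels–Alder reaction with a chiral oxazaborolidinium Lewis acid, in which the diene bonds through its C1 terminus to the β-carbon of the enal (silyloxy carbon para to C10), suprafacial addition to the (E)-enal places the C10 methyl and C9 silyloxymethyl groups cis, and the catalyst should fix the absolute configuration of C9 and C10 by directing the diene to the Re face of the α-carbon.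

Step 7
Reactants: 11 (1R,6R)-6-{[(tert-butyldiphenylsilyl)oxy]methyl}-1-methyl-4-[(triisopropylsilyl)oxy]cyclohex-3-ene-1-carbaldehyde
Product: 12 (1R,6R)-6-{[(tert-butyldiphenylsilyl)oxy]methyl}-1-methyl-4-oxocyclohex-2-ene-1-carbaldehyde
Conditions: Pd(OAc)2 (1.1 equiv), MeCN, 40 °C
Reagents that add atoms: none
Why: Saegusa–Ito oxidation, in which palladation of the silyl enol ether at C6 is followed by β-hydride elimination from C5 (the only β-hydrogens), so the C5=C6 enone should form regiospecifically; the aldehyde cannot enolise.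

Step 8
Reactants: 12 (1R,6R)-6-{[(tert-butyldiphenylsilyl)oxy]methyl}-1-methyl-4-oxocyclohex-2-ene-1-carbaldehyde
Product: 15 (1R,4S,6R)-6-{[(tert-butyldiphenylsilyl)oxy]methyl}-4-hydroxy-1-methylcyclohex-2-ene-1-carbaldehyde, via acetal enone 13 (not isolated), via acetal alcohol 14 (not isolated)
Conditions: CeCl3·7H2O, HC(OMe)3, MeOH, rt; then NaBH4, −78 °C; then 1 M HCl, THF, 0 °C
Reagents that add atoms: water, O
Why: Luche reduction after in situ acetalisation of the formyl group (chemoselective ketone reduction beside an aldehyde), in which hydride should add 1,2 to the enone from the face opposite the C9 substituent, as with 5-substituted cyclohexenones, so that the new C7 carbinol (S) is cis to the C9 silyloxymethyl group, and the acidic work-up returns the aldehyde.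

Step 9
Reactants: 15 (1R,4S,6R)-6-{[(tert-butyldiphenylsilyl)oxy]methyl}-4-hydroxy-1-methylcyclohex-2-ene-1-carbaldehyde; 4 [(3-methylbuta-1,2-dien-1-yl)sulfonyl]benzene
Product: 19 (4aR,5R,8aS)-5-{[(tert-butyldiphenylsilyl)oxy]methyl}-1,1,4a-trimethyl-3-(phenylsulfonyl)-4a,5,6,8a-tetrahydronaphthalen-2(1H)-one, via vinyl ether carbanion 16 (not isolated), via keto sulfone enolate 17 (not isolated), via aldolate 18 (not isolated)
Conditions: KH (1.1 equiv), THF, 0 °C; then HMPA, 20 to 50 °C; then AcOH, piperidine (cat.), 60 °C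
Reagents that add atoms: none
Why: The potassium alkoxide of 15 adds to the central allene carbon of 4 to give the 2-(sulfonylmethyl)allyl vinyl ether carbanion 16, which undergoes a carbanion-accelerated Claisen rearrangement ([3,3]-sigmatropic shift) that forms C4–C5 with its gem-dimethyl group and releases the keto sulfone enolate 17; this enolate adds to the neighbouring C1 aldehyde (aldol, C1–C2) and the aldol is dehydrated by piperidinium acetate (Knoevenagel condensation). The closest known reaction type is the tandem alkoxide addition and carbanion-accelerated Claisen rearrangement of allenyl sulfones with allylic alcohols, followed by the Knoevenagel condensation of a β-keto sulfone. Ring A is closed by a 6-(enolendo)-exo-trig aldol addition of C2 to C1, after C4 and C5 have been joined by the sigmatropic shift, which itself closes no ring. The only new stereocenter, C5, is set by suprafacial 1,3-transfer of chirality from the C7 carbinol across C5=C6, so that the C4–C5 bond forms on the face that carried the C7–O bond, cis to the C10 methyl group, which gives the trans ring fusion. The step needs site selectivity (alkoxide addition to the allene before any anion attacks the aldehyde) and regioselectivity in the shift: the first should be secured by the high electrophilicity of the allenyl sulfone, the trans arrangement of C7–O and the formyl group (no lactol, no aldol before the shift) and the non-enolisable quaternary C10, the second by the single allylic terminus C5 and by the sulfone, which makes only the C4 end of the oxyallyl anion productive.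

Step 10
Reactants: 19 (4aR,5R,8aS)-5-{[(tert-butyldiphenylsilyl)oxy]methyl}-1,1,4a-trimethyl-3-(phenylsulfonyl)-4a,5,6,8a-tetrahydronaphthalen-2(1H)-one
Product: 21 (4aR,5R,8aS)-5-{[(tert-butyldiphenylsilyl)oxy]methyl}-1,1,4a-trimethyl-3,4,4a,5,6,8a-hexahydronaphthalen-2(1H)-one, via keto sulfone 20 (not isolated)
Conditions: Zn dust, AcOH, THF, rt to 50 °C
Reagents that add atoms: none
Why: dissolving-metal reduction, in which the doubly activated C1=C2 alkene should be reduced first (conjugate reduction) and the resulting β-keto sulfone then lose sulfinate (reductive desulfonylation), while the isolated C6=C7 alkene and the silyl ether are inert.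

Step 11
Reactants: 21 (4aR,5R,8aS)-5-{[(tert-butyldiphenylsilyl)oxy]methyl}-1,1,4a-trimethyl-3,4,4a,5,6,8a-hexahydronaphthalen-2(1H)-one
Product: 22 (2R,4aR,5R,8aS)-5-{[(tert-butyldiphenylsilyl)oxy]methyl}-1,1,4a-trimethyl-1,2,3,4,4a,5,6,8a-octahydronaphthalen-2-ol
Conditions: NaBH4, MeOH/CH2Cl2, −20 °C
Reagents that add atoms: none
Why: borohydride reduction of a 4,4-dimethyl-3-ketone in a trans-decalin should proceed by axial attack from the face opposite the axial C4 and C10 methyl groups, giving the equatorial C3 alcohol (3R, cis to the C10 methyl).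

Step 12
Reactants: 22 (2R,4aR,5R,8aS)-5-{[(tert-butyldiphenylsilyl)oxy]methyl}-1,1,4a-trimethyl-1,2,3,4,4a,5,6,8a-octahydronaphthalen-2-ol
Product: 23 (2R,4aR,5R,8aS)-5-{[(tert-butyldiphenylsilyl)oxy]methyl}-1,1,4a-trimethyl-1,2,3,4,4a,5,6,8a-octahydronaphthalen-2-yl 3-methylbutanoate
Conditions: 3-methylbutanoyl chloride, pyridine, DMAP (cat.), CH2Cl2, rt
Reagents that add atoms: 3-methylbutanoyl chloride, CC(C)CC(=O)Cl
Why: DMAP-catalysed acylation installs the ester of the target, which also protects the C3 alcohol during the oxidation in step 13.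

Step 13
Reactants: 23 (2R,4aR,5R,8aS)-5-{[(tert-butyldiphenylsilyl)oxy]methyl}-1,1,4a-trimethyl-1,2,3,4,4a,5,6,8a-octahydronaphthalen-2-yl 3-methylbutanoate
Product: 24 (2R,4aR,5R,8aS)-5-{[(tert-butyldiphenylsilyl)oxy]methyl}-1,1,4a-trimethyl-6-oxo-1,2,3,4,4a,5,6,8a-octahydronaphthalen-2-yl 3-methylbutanoate
Conditions: CrO3, 3,5-dimethylpyrazole, CH2Cl2, −20 °C
Reagents that add atoms: chromium trioxide, O=[Cr](=O)=O
Why: allylic oxidation of a cyclohexene to the enone with the CrO3–3,5-dimethylpyrazole complex should take place at the allylic methylene C8, because the other allylic position, C5, is a methine flanked by two quaternary carbons and cannot give a ketone.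

Step 14
Reactants: 24 (2R,4aR,5R,8aS)-5-{[(tert-butyldiphenylsilyl)oxy]methyl}-1,1,4a-trimethyl-6-oxo-1,2,3,4,4a,5,6,8a-octahydronaphthalen-2-yl 3-methylbutanoate
Product: 25 (2R,4aR,5R,8aS)-5-{[(tert-butyldiphenylsilyl)oxy]methyl}-1,1,4a-trimethyl-6-oxodecahydronaphthalen-2-yl 3-methylbutanoate
Conditions: H2 (1 atm), Pd/C, EtOAc, rt
Reagents that add atoms: none
Why: heterogeneous hydrogenation of the enone C6=C7 bond under neutral conditions creates no stereocenter and should leave C9, the ester and the silyl ether untouched.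

Step 15
Reactants: 25 (2R,4aR,5R,8aS)-5-{[(tert-butyldiphenylsilyl)oxy]methyl}-1,1,4a-trimethyl-6-oxodecahydronaphthalen-2-yl 3-methylbutanoate
Product: 26 (2R,4aR,5R,8aS)-5-{[(tert-butyldiphenylsilyl)oxy]methyl}-1,1,4a-trimethyl-6-methylidenedecahydronaphthalen-2-yl 3-methylbutanoate
Conditions: Zn, CH2Br2, TiCl4, THF/CH2Cl2, 0 °C to rt
Reagents that add atoms: dibromomethane, BrCBr
Why: Lombardo methylenation with the non-basic zinc–titanium methylene reagent should convert the hindered C8 ketone to the exocyclic alkene without enolisation, so that C9 is not epimerised and the β-silyloxy group is not eliminated, and it does not attack the ester.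

Step 16
Reactants: 26 (2R,4aR,5R,8aS)-5-{[(tert-butyldiphenylsilyl)oxy]methyl}-1,1,4a-trimethyl-6-methylidenedecahydronaphthalen-2-yl 3-methylbutanoate
Product: 27 (2R,4aR,5R,8aS)-5-(hydroxymethyl)-1,1,4a-trimethyl-6-methylidenedecahydronaphthalen-2-yl 3-methylbutanoate
Conditions: TBAF, AcOH, THF, rt
Reagents that add atoms: none
Why: fluoride cleavage of the silyl ether, buffered with acetic acid so that the hindered secondary ester should survive.

Step 17
Reactants: 27 (2R,4aR,5R,8aS)-5-(hydroxymethyl)-1,1,4a-trimethyl-6-methylidenedecahydronaphthalen-2-yl 3-methylbutanoate; 28 7-hydroxy-2H-chromen-2-one (umbelliferone)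
Product: 29 (2R,4aR,5R,8aS)-1,1,4a-trimethyl-6-methylidene-5-{[(2-oxo-2H-chromen-7-yl)oxy]methyl}decahydronaphthalen-2-yl 3-methylbutanoate (CNP0295317.1)
Conditions: PPh3, DIAD, THF, 0 °C to rt
Reagents that add atoms: none
Why: Mitsunobu etherification of the primary C11 alcohol with the acidic phenol should form the aryl ether without touching any stereocenter, and it is placed last so that the coumarin never meets hydride, hydrogenation or dissolving-metal conditions.

**Compound list**
1 | 2-methylbut-3-yn-2-ol | CC(C)(O)C#C | starting material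
2 | 2-methylbut-3-yn-2-yl benzenesulfenate | CC(C)(OSc1ccccc1)C#C | intermediate
3 | [(3-methylbuta-1,2-dien-1-yl)sulfinyl]benzene (racemic at sulfur) | CC(C)=C=CS(=O)c1ccccc1 | intermediate
4 | [(3-methylbuta-1,2-dien-1-yl)sulfonyl]benzene | CC(C)=C=CS(=O)(=O)c1ccccc1 | intermediate
5 | but-3-en-2-one | CC(=O)C=C | starting material
6 | 2-[(triisopropylsilyl)oxy]buta-1,3-diene | C=CC(=C)O[Si](C(C)C)(C(C)C)C(C)C | intermediate
7 | 3-methylbut-2-en-1-ol | CC(C)=CCO | starting material
8 | tert-butyl[(3-methylbut-2-en-1-yl)oxy]diphenylsilane | CC(C)=CCO[Si](c1ccccc1)(c1ccccc1)C(C)(C)C | intermediate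
9 | (E)-4-[(tert-butyldiphenylsilyl)oxy]-2-methylbut-2-en-1-ol | OC/C(C)=C/CO[Si](c1ccccc1)(c1ccccc1)C(C)(C)C | intermediate
10 | (E)-4-[(tert-butyldiphenylsilyl)oxy]-2-methylbut-2-enal | O=C/C(C)=C/CO[Si](c1ccccc1)(c1ccccc1)C(C)(C)C | intermediate
11 | (1R,6R)-6-{[(tert-butyldiphenylsilyl)oxy]methyl}-1-methyl-4-[(triisopropylsilyl)oxy]cyclohex-3-ene-1-carbaldehyde | C1C(O[Si](C(C)C)(C(C)C)C(C)C)=CC[C@@](C)(C=O)[C@@H]1CO[Si](c1ccccc1)(c1ccccc1)C(C)(C)C | intermediate
12 | (1R,6R)-6-{[(tert-butyldiphenylsilyl)oxy]methyl}-1-methyl-4-oxocyclohex-2-ene-1-carbaldehyde | C1C(=O)C=C[C@@](C)(C=O)[C@@H]1CO[Si](c1ccccc1)(c1ccccc1)C(C)(C)C | intermediate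
13 | (4R,5R)-5-{[(tert-butyldiphenylsilyl)oxy]methyl}-4-(dimethoxymethyl)-4-methylcyclohex-2-en-1-one | C1C(=O)C=C[C@@](C)(C(OC)OC)[C@@H]1CO[Si](c1ccccc1)(c1ccccc1)C(C)(C)C | intermediate
14 | (1S,4R,5R)-5-{[(tert-butyldiphenylsilyl)oxy]methyl}-4-(dimethoxymethyl)-4-methylcyclohex-2-en-1-ol | C1[C@H](O)C=C[C@@](C)(C(OC)OC)[C@@H]1CO[Si](c1ccccc1)(c1ccccc1)C(C)(C)C | intermediate
15 | (1R,4S,6R)-6-{[(tert-butyldiphenylsilyl)oxy]methyl}-4-hydroxy-1-methylcyclohex-2-ene-1-carbaldehyde | C1[C@H](O)C=C[C@@](C)(C=O)[C@@H]1CO[Si](c1ccccc1)(c1ccccc1)C(C)(C)C | intermediate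
16 | potassium α-sulfonyl carbanion of (1R,4S,6R)-6-{[(tert-butyldiphenylsilyl)oxy]methyl}-1-methyl-4-{[3-methyl-1-(phenylsulfonyl)but-2-en-2-yl]oxy}cyclohex-2-ene-1-carbaldehyde | C1[C@H](OC([CH-]S(=O)(=O)c2ccccc2)=C(C)C)C=C[C@@](C)(C=O)[C@@H]1CO[Si](c1ccccc1)(c1ccccc1)C(C)(C)C.[K+] | intermediate
17 | potassium enolate of (1R,2S,6R)-6-{[(tert-butyldiphenylsilyl)oxy]methyl}-1-methyl-2-[2-methyl-3-oxo-4-(phenylsulfonyl)butan-2-yl]cyclohex-3-ene-1-carbaldehyde | C1C=C[C@H](C(C)(C)C(=O)[CH-]S(=O)(=O)c2ccccc2)[C@@](C)(C=O)[C@@H]1CO[Si](c1ccccc1)(c1ccccc1)C(C)(C)C.[K+] | intermediate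
18 | potassium aldolate of (4aR,5R,8aS)-5-{[(tert-butyldiphenylsilyl)oxy]methyl}-4-hydroxy-1,1,4a-trimethyl-3-(phenylsulfonyl)-3,4,4a,5,6,8a-hexahydronaphthalen-2(1H)-one (epimers at C3 and C4) | C1C=C[C@@H]2C(C)(C)C(=O)C(S(=O)(=O)c3ccccc3)C([O-])[C@@]2(C)[C@@H]1CO[Si](c1ccccc1)(c1ccccc1)C(C)(C)C.[K+] | intermediate
19 | (4aR,5R,8aS)-5-{[(tert-butyldiphenylsilyl)oxy]methyl}-1,1,4a-trimethyl-3-(phenylsulfonyl)-4a,5,6,8a-tetrahydronaphthalen-2(1H)-one | C1C=C[C@@H]2C(C)(C)C(=O)C(S(=O)(=O)c3ccccc3)=C[C@@]2(C)[C@@H]1CO[Si](c1ccccc1)(c1ccccc1)C(C)(C)C | intermediate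
20 | (4aR,5R,8aS)-5-{[(tert-butyldiphenylsilyl)oxy]methyl}-1,1,4a-trimethyl-3-(phenylsulfonyl)-3,4,4a,5,6,8a-hexahydronaphthalen-2(1H)-one (epimers at C3) | C1C=C[C@@H]2C(C)(C)C(=O)C(S(=O)(=O)c3ccccc3)C[C@@]2(C)[C@@H]1CO[Si](c1ccccc1)(c1ccccc1)C(C)(C)C | intermediate
21 | (4aR,5R,8aS)-5-{[(tert-butyldiphenylsilyl)oxy]methyl}-1,1,4a-trimethyl-3,4,4a,5,6,8a-hexahydronaphthalen-2(1H)-one | C1C=C[C@@H]2C(C)(C)C(=O)CC[C@@]2(C)[C@@H]1CO[Si](c1ccccc1)(c1ccccc1)C(C)(C)C | intermediate
22 | (2R,4aR,5R,8aS)-5-{[(tert-butyldiphenylsilyl)oxy]methyl}-1,1,4a-trimethyl-1,2,3,4,4a,5,6,8a-octahydronaphthalen-2-ol | C1C=C[C@@H]2C(C)(C)[C@H](O)CC[C@@]2(C)[C@@H]1CO[Si](c1ccccc1)(c1ccccc1)C(C)(C)C | intermediate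
23 | (2R,4aR,5R,8aS)-5-{[(tert-butyldiphenylsilyl)oxy]methyl}-1,1,4a-trimethyl-1,2,3,4,4a,5,6,8a-octahydronaphthalen-2-yl 3-methylbutanoate | C1C=C[C@@H]2C(C)(C)[C@H](OC(=O)CC(C)C)CC[C@@]2(C)[C@@H]1CO[Si](c1ccccc1)(c1ccccc1)C(C)(C)C | intermediate
24 | (2R,4aR,5R,8aS)-5-{[(tert-butyldiphenylsilyl)oxy]methyl}-1,1,4a-trimethyl-6-oxo-1,2,3,4,4a,5,6,8a-octahydronaphthalen-2-yl 3-methylbutanoate | O=C1C=C[C@@H]2C(C)(C)[C@H](OC(=O)CC(C)C)CC[C@@]2(C)[C@@H]1CO[Si](c1ccccc1)(c1ccccc1)C(C)(C)C | intermediate
25 | (2R,4aR,5R,8aS)-5-{[(tert-butyldiphenylsilyl)oxy]methyl}-1,1,4a-trimethyl-6-oxodecahydronaphthalen-2-yl 3-methylbutanoate | O=C1CC[C@@H]2C(C)(C)[C@H](OC(=O)CC(C)C)CC[C@@]2(C)[C@@H]1CO[Si](c1ccccc1)(c1ccccc1)C(C)(C)C | intermediate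
26 | (2R,4aR,5R,8aS)-5-{[(tert-butyldiphenylsilyl)oxy]methyl}-1,1,4a-trimethyl-6-methylidenedecahydronaphthalen-2-yl 3-methylbutanoate | C=C1CC[C@@H]2C(C)(C)[C@H](OC(=O)CC(C)C)CC[C@@]2(C)[C@@H]1CO[Si](c1ccccc1)(c1ccccc1)C(C)(C)C | intermediate
27 | (2R,4aR,5R,8aS)-5-(hydroxymethyl)-1,1,4a-trimethyl-6-methylidenedecahydronaphthalen-2-yl 3-methylbutanoate | C=C1CC[C@@H]2C(C)(C)[C@H](OC(=O)CC(C)C)CC[C@@]2(C)[C@@H]1CO | intermediate
28 | 7-hydroxy-2H-chromen-2-one (umbelliferone) | Oc1ccc2ccc(=O)oc2c1 | starting material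
29 | (2R,4aR,5R,8aS)-1,1,4a-trimethyl-6-methylidene-5-{[(2-oxo-2H-chromen-7-yl)oxy]methyl}decahydronaphthalen-2-yl 3-methylbutanoate (CNP0295317.1) | C=C1CC[C@@H]2C(C)(C)[C@H](OC(=O)CC(C)C)CC[C@@]2(C)[C@@H]1COc1ccc2ccc(=O)oc2c1 | target

**Step count and risks**
Total step count: 17. Longest linear sequence: 14 steps (steps 4 to 17).

Steps most likely to fail:

Step 9 (key step). The free formyl group may be consumed by the alkoxide or by the sulfonyl carbanion (intermolecular aldol addition or hydride transfer) before the sigmatropic shift, and the shift itself may be slow because it must pass through the conformer with a pseudoaxial C7–O bond. The fallback separates the events and keeps the aldehyde masked. It sets out from 14, which is isolated when the acidic work-up of step 8 is left out. Addition of 14 to 4 with a catalytic amount of KH in THF should give the neutral allyl vinyl ether acetal F1. Stoichiometric KH in THF/HMPA should then bring about the carbanion-accelerated Claisen rearrangement to the keto sulfone acetal F2. Aqueous HCl in THF should unmask the keto aldehyde F3, and piperidinium acetate should close ring A by Knoevenagel condensation, which comes back to the route at 19.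

Step 6. The trisubstituted enal may add too slowly to the 2-silyloxy diene, so that acid-induced loss of the silyl enol ether of the diene or poor facial discrimination takes over. The fallback sets out from 10 and uses a far more nucleophilic diene under a different mode of activation. A Diels–Alder reaction of 10 with commercial (E)-1-(dimethylamino)-3-(tert-butyldimethylsilyloxy)buta-1,3-diene, under hydrogen-bond catalysis by a 1-naphthyl TADDOL, should give the amino silyl enol ether F4. Work-up with aqueous HCl in THF should cleave the silyl enol ether and eliminate dimethylamine, which comes back to the route at 12 and makes step 7 unnecessary.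

Step 13. Hydrogen abstraction may occur with allylic transposition or at C5, giving regioisomeric oxidation, and over-oxidation is possible. The fallback sets out from 23 and delivers oxygen by a pericyclic path that cannot transpose. SeO2 (catalytic) with t-BuOOH in CH2Cl2 (ene reaction, then [2,3]-sigmatropic shift, favouring the allylic methylene) should give the C8 allylic alcohol F5. Dess–Martin periodinane should then oxidise F5 to the enone, which comes back to the route at 24.

Further compounds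
F1 | step 9 | O-[3-methyl-1-(phenylsulfonyl)but-2-en-2-yl] ether of 14: tert-butyl{[(1R,2R,5S)-2-(dimethoxymethyl)-2-methyl-5-{[3-methyl-1-(phenylsulfonyl)but-2-en-2-yl]oxy}cyclohex-3-en-1-yl]methoxy}diphenylsilane | C1[C@H](OC(CS(=O)(=O)c2ccccc2)=C(C)C)C=C[C@@](C)(C(OC)OC)[C@@H]1CO[Si](c1ccccc1)(c1ccccc1)C(C)(C)C
F2 | step 9 | dimethyl acetal of F3 | C1C=C[C@H](C(C)(C)C(=O)CS(=O)(=O)c2ccccc2)[C@@](C)(C(OC)OC)[C@@H]1CO[Si](c1ccccc1)(c1ccccc1)C(C)(C)C
F3 | step 9 | (1R,2S,6R)-6-{[(tert-butyldiphenylsilyl)oxy]methyl}-1-methyl-2-[2-methyl-3-oxo-4-(phenylsulfonyl)butan-2-yl]cyclohex-3-ene-1-carbaldehyde | C1C=C[C@H](C(C)(C)C(=O)CS(=O)(=O)c2ccccc2)[C@@](C)(C=O)[C@@H]1CO[Si](c1ccccc1)(c1ccccc1)C(C)(C)C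
F4 | step 6 | (1S,6R)-6-{[(tert-butyldiphenylsilyl)oxy]methyl}-4-[(tert-butyldimethylsilyl)oxy]-2-(dimethylamino)-1-methylcyclohex-3-ene-1-carbaldehyde (epimers at C2) | C1C(O[Si](C)(C)C(C)(C)C)=CC(N(C)C)[C@@](C)(C=O)[C@@H]1CO[Si](c1ccccc1)(c1ccccc1)C(C)(C)C
F5 | step 13 | (2R,4aR,5R,8aS)-5-{[(tert-butyldiphenylsilyl)oxy]methyl}-6-hydroxy-1,1,4a-trimethyl-1,2,3,4,4a,5,6,8a-octahydronaphthalen-2-yl 3-methylbutanoate (epimers at C6) | OC1C=C[C@@H]2C(C)(C)[C@H](OC(=O)CC(C)C)CC[C@@]2(C)[C@@H]1CO[Si](c1ccccc1)(c1ccccc1)C(C)(C)C
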